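Take the midnight table below and read its target column against its substrate column.

| flask | substrate | partner | temperature | remark | time |
|---|---|---|---|---|---|
| winter | 0.40 M | 0.70 equiv | 25 °C | run made earlier |  |
| noon | 0.60 M | 0.70 equiv | 36 °C | run made earlier |  |
| midnight | 0.80 M | 1.4 equiv | 25 °C | run made earlier |  |
| alder | 0.80 M | 0.700 equiv | 20 °C |  | 8.0 min |
| birch | 0.80 M | 0.700 equiv | 40 °C |  | 8.0 min |

| run | time / min | target / % | substrate / % |
|---|---|---|---|
| winter | 0.500 | 0.3 | 92.9 |
| winter | 0.833 | 0 | 93.2 |
| winter | 1.33 | 0 | 86.9 |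
| winter | 2.50 | 2.3 | 79.4 |
| winter | 4.00 | 0.7 | 67.7 |
| winter | 6.00 | 3.0 | 56.4 |
| noon | 0.200 | 0 | 91.6 |
| noon | 0.667 | 0.2 | 78.5 |
| noon | 1.00 | 1.9 | 71.5 |
| noon | 2.00 | 3.1 | 54.7 |
| noon | 2.50 | 5.0 | 51.9 |
| midnight | 0.500 | 0 | 95.6 |
| midnight | 1.00 | 1.9 | 91.8 |
| midnight | 2.00 | 0.9 | 82.1 |
| midnight | 3.00 | 3.1 | 74.4 |
| midnight | 6.00 | 8.0 | 55.8 |

(standard deviation of a reading: 1 percentage point)

- the flask with the highest amount of target, in percent of the substrate charged ("all alike" if they lie within 1.5 percentage points) (alder / birch / all alike)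
- final target, as a percentage of the substrate charged, in alder
- final target, as a percentage of the substrate charged, in birch



Midnight's substrate fell to 74.4% at 3.00 min and 55.8% at 6.00 min; I read the last row as a first-order rate of 0.0972 min⁻¹. Between those rows the readings of lost substrate grew 1.73 times and those of target 2.58 times. So I tried target as following the area under lost substrate against time, which I call exposure: with first-order loss, it is the time minus the lost fraction over the rate. Midnight's last row gives 1.45 min of exposure, so 0.0550 min⁻¹ of target per unit, a pseudo-first-order constant.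

For alder, the charged c(partner) is half of midnight's. Noon's last row reads 0.262 min⁻¹, faster than midnight's; winter, at midnight's temperature with a different charge, reads 0.0955 min⁻¹, close to midnight's, so I put the difference down to temperature. Taking the logarithm of the rate as straight in temperature gives a factor 0.637 at 20 °C, which I assumed target's step shares. That makes the alder target constant per minute of exposure 0.0175 min⁻¹. With a substrate rate of 0.0619 min⁻¹, alder's exposure is 1.69 min, and I expected 2.96% target. For birch the factor is 3.87, and the same steps, which keep c(partner) at its charge, give 58.3%.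

The forecast said birch, with alder at 3% (1.5% to 5.5%) and birch at 40% (25% to 55%), noting “Target lags, and most lost substrate is unaccounted for”. My birch figure stood higher than the forecast's.

Alder gave 2.96% and birch 31.5%, so birch held more than alder.

    partner → second intermediate (k = 0.0918 s⁻¹, Ea = 79.0 kJ mol⁻¹)
    open intermediate + second intermediate → target (k = 0.00412 M⁻¹ s⁻¹, Ea = 69.0 kJ mol⁻¹)
    partner → decomposition product (k = 1.66 × 10⁻⁵ s⁻¹, Ea = 107 kJ mol⁻¹)
    substrate ⇌ open intermediate (K = 1.20, k = 0.0102 s⁻¹, Ea = 91.0 kJ mol⁻¹, ΔH = −48.0 kJ mol⁻¹)
    (constants at 40 °C)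

With the 65.3% substrate that alder held at 8.00 min, exposure comes to 1.48 min, and 0.0175 min⁻¹ gives 2.59%, against 2.96%. Alder's partner was then down to 0.38% of its charge, and second intermediate stood at 0.534 M. Alder read at 15 min instead held 47.1% substrate, an exposure of 4.46 min; 0.0175 min⁻¹ gives 7.81%, and that flask held 8.61% target.

The runs come from a simulation for an exercise; scatter was added.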